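The 18-membered ring is disconnected at the diaryl ether bond between C2 of the trioxygenated ring B and the oxygen on the meta-substituted ring C. The key step exploits the hydroxyl on the neighbouring C3: it is carried as a formyl group, which activates a C2 fluoride for intramolecular SNAr and later becomes the OH by Baeyer–Villiger (Dakin) oxidation. The precursor is an open-chain tetra-aryl compound with a 2-fluoro-3-formyl-4-methoxyphenyl end and a silyl-masked ring C phenol; fluoride unmasks the phenoxide and closes the macrocycle in one operation. Both CH2CH2 bridges come from B-alkyl Suzuki couplings, so no alkene reduction is needed.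

Key step: step 6

Remark: the target is achiral, so no stereocontrol is needed; rings are lettered A (para-phenylene), B (trioxygenated: C1 bridge carbon, C2 ether oxygen, C3 and C4 hydroxyl), C (meta-phenylene) and D (hydroxylated ring carrying the second ether oxygen); compounds 1, 3, 6 and 8 are assumed to be purchasable.

Step 1
Reactants: 1 isovanillin (3-hydroxy-4-methoxybenzaldehyde)
Product: 2 2-methoxy-5-vinylphenol
Conditions: Ph3PCH3Br (2.4 equiv), KOtBu (2.4 equiv), THF, 0 °C to rt
Reagents that add atoms: methyltriphenylphosphonium bromide, C[P+](c1ccccc1)(c1ccccc1)c1ccccc1.[Br-]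
Why: A Wittig methylenation should convert the formyl group into the vinyl group, the phenoxide formed by the extra base being meta to the aldehyde and therefore not deactivating it by resonance.

Step 2
Reactants: 2 2-methoxy-5-vinylphenol; 3 (3-bromophenoxy)triisopropylsilane
Product: 5 2-methoxy-5-{2-[3-(triisopropylsilyloxy)phenyl]ethyl}phenol, via alkylborane 4 (not isolated)
Conditions: 9-BBN (2.2 equiv), THF, 0 °C to rt; then 3, Pd(dppf)Cl2 (5 mol%), aq. K3PO4, DMF, 60 °C
Reagents that add atoms: none
Why: Anti-Markovnikov hydroboration of the styrene with 9-BBN (one further equivalent is consumed by the phenol O–H) followed by B-alkyl Suzuki–Miyaura coupling with the aryl bromide should give the CH2CH2 bridge directly at the saturated oxidation level, the triisopropylsilyl ether being stable to aqueous phosphate.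

Step 3
Reactants: 5 2-methoxy-5-{2-[3-(triisopropylsilyloxy)phenyl]ethyl}phenol; 6 4-vinylphenylboronic acid
Product: 7 triisopropyl(3-{2-[4-methoxy-3-(4-vinylphenoxy)phenyl]ethyl}phenoxy)silane
Conditions: Cu(OAc)2 (1 equiv), pyridine (5 equiv), 4 Å MS, CH2Cl2, dry air, rt
Reagents that add atoms: none
Why: Chan–Lam–Evans O-arylation by the arylboronic acid, with divalent copper turned over by oxygen, should arylate the only free phenol at room temperature under conditions free of fluoride and strong base, so the silyl ether and the styrene survive.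

Step 4
Reactants: 8 4-bromo-3-fluoroanisole
Product: 10 3-bromo-2-fluoro-6-methoxybenzaldehyde, via aryllithium 9 (not isolated)
Conditions: LiN(iPr)2, THF, −78 °C; DMF, −78 °C to 0 °C; aq. HCl
Reagents that add atoms: N,N-dimethylformamide, CN(C)C=O
Why: Directed ortho-metalation should take place at the most acidic C–H, the one flanked by fluorine and methoxy, with the hindered amide base leaving the C–Br bond untouched at −78 °C, and formylation of the aryllithium with DMF then gives the aldehyde on acidic work-up.

Step 5
Reactants: 7 triisopropyl(3-{2-[4-methoxy-3-(4-vinylphenoxy)phenyl]ethyl}phenoxy)silane; 10 3-bromo-2-fluoro-6-methoxybenzaldehyde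
Product: 12 2-fluoro-6-methoxy-3-{2-[4-(2-methoxy-5-{2-[3-(triisopropylsilyloxy)phenyl]ethyl}phenoxy)phenyl]ethyl}benzaldehyde, via alkylborane 11 (not isolated)
Conditions: 9-BBN (1.05 equiv), THF, 0 °C to rt; then aq. K3PO4, 10, Pd(dppf)Cl2 (5 mol%), DMF, 50 °C
Reagents that add atoms: none
Why: Hydroboration of the terminal alkene with 9-BBN and B-alkyl Suzuki–Miyaura coupling, the aldehyde-bearing bromide being added only after all B–H has been consumed and quenched with aqueous base, should join ring A to C1 of ring B by oxidative addition of zerovalent palladium into the C–Br bond, which is far more reactive than the C–F bond.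

Step 6
Reactants: 12 2-fluoro-6-methoxy-3-{2-[4-(2-methoxy-5-{2-[3-(triisopropylsilyloxy)phenyl]ethyl}phenoxy)phenyl]ethyl}benzaldehyde
Product: 14 macrocyclic aldehyde (O-methylated marchantin H skeleton with OMe on ring D and at C4 of ring B and a formyl group at C3 of ring B), via cesium phenoxide 13 (not isolated)
Conditions: CsF (3 equiv), 4 Å MS, DMSO, 110 °C, slow addition of 12 (final 0.002 M)
Reagents that add atoms: none
Why: Fluoride attacks silicon and liberates the ring C phenoxide 13, which adds to the fluorine-bearing C2 of ring B to give a Meisenheimer anion whose charge is delocalized onto the ortho formyl group at C3; loss of fluoride then forms the C2–O bond and returns the fluoride that keeps the desilylation going, so the phenoxide is only ever present at low concentration. The closest known reaction types are the intramolecular SNAr macroetherification of phenols with ortho-activated fluoroarenes used for cyclic diaryl ethers and the fluoride-triggered coupling of aryl silyl ethers with activated aryl fluorides. The only ring closed is the 18-membered macrocycle, formed end to end by addition–elimination at an sp2 carbon under high dilution. No stereocentre is created. The step needs site selectivity and intramolecular over intermolecular reaction: the first is secured because every other oxygen is a methyl or diaryl ether and only one carbon carries a leaving group activated by a carbonyl, the second by slow addition to a dilute solution and by the two flexible CH2CH2 bridges that let the chain ends meet without strain.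

Step 7
Reactants: 14 macrocyclic aldehyde
Product: 16 macrocyclic phenol (C3 hydroxyl of ring B free; OMe on ring D and at C4 of ring B), via aryl formate 15 (not isolated)
Conditions: mCPBA (1.5 equiv), CH2Cl2, 0 °C to rt; aq. NaHCO3 wash; then K2CO3 (cat.), MeOH, rt
Reagents that add atoms: meta-chloroperoxybenzoic acid, OOC(=O)c1cccc(Cl)c1
Why: Baeyer–Villiger oxidation of the aldehyde (Dakin-type) should proceed with migration of the electron-rich 2,6-dioxygenated aryl group to give the aryl formate, which base-catalysed methanolysis cleaves to the C3 phenol.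

Step 8
Reactants: 16 macrocyclic phenol
Product: 17 marchantin H
Conditions: BBr3 (6 equiv), CH2Cl2, −78 °C to rt; then H2O
Reagents that add atoms: none
Why: BBr3 should cleave both aryl methyl ethers through Lewis acid–base complexation and bromide attack at the methyl groups (aryl methyl ether cleavage), whereas the two diaryl ether bonds are inert because neither aryl carbon can be attacked by bromide.

Compound list

1 | isovanillin (3-hydroxy-4-methoxybenzaldehyde) | COc1ccc(C=O)cc1O | starting material
2 | 2-methoxy-5-vinylphenol | COc1ccc(C=C)cc1O | intermediate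
3 | (3-bromophenoxy)triisopropylsilane | CC(C)[Si](Oc1cccc(Br)c1)(C(C)C)C(C)C | starting material
4 | B-alkyl-9-BBN from 2 with the phenol oxygen also borylated (not isolated) | COc1ccc(CCB2C3CCCC2CCC3)cc1OB1C2CCCC1CCC2 | intermediate
5 | 2-methoxy-5-{2-[3-(triisopropylsilyloxy)phenyl]ethyl}phenol | COc1ccc(CCc2cccc(O[Si](C(C)C)(C(C)C)C(C)C)c2)cc1O | intermediate
6 | 4-vinylphenylboronic acid | OB(O)c1ccc(C=C)cc1 | starting material
7 | triisopropyl(3-{2-[4-methoxy-3-(4-vinylphenoxy)phenyl]ethyl}phenoxy)silane | COc1ccc(CCc2cccc(O[Si](C(C)C)(C(C)C)C(C)C)c2)cc1Oc1ccc(C=C)cc1 | intermediate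
8 | 4-bromo-3-fluoroanisole | COc1ccc(Br)c(F)c1 | starting material
9 | (3-bromo-2-fluoro-6-methoxyphenyl)lithium (not isolated) | COc1ccc(Br)c(F)c1[Li] | intermediate
10 | 3-bromo-2-fluoro-6-methoxybenzaldehyde | COc1ccc(Br)c(F)c1C=O | intermediate
11 | B-alkyl-9-BBN from 7 (not isolated) | COc1ccc(CCc2cccc(O[Si](C(C)C)(C(C)C)C(C)C)c2)cc1Oc1ccc(CCB2C3CCCC2CCC3)cc1 | intermediate
12 | 2-fluoro-6-methoxy-3-{2-[4-(2-methoxy-5-{2-[3-(triisopropylsilyloxy)phenyl]ethyl}phenoxy)phenyl]ethyl}benzaldehyde | COc1ccc(CCc2cccc(O[Si](C(C)C)(C(C)C)C(C)C)c2)cc1Oc1ccc(CCc2ccc(OC)c(C=O)c2F)cc1 | intermediate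
13 | cesium phenoxide formed by desilylation of 12 (not isolated) | [Cs+].[O-]c1cccc(CCc2ccc(OC)c(Oc3ccc(CCc4ccc(OC)c(C=O)c4F)cc3)c2)c1 | intermediate
14 | macrocyclic aldehyde (formyl at C3 of ring B; OMe on ring D and at C4 of ring B) | COc1ccc2cc1Oc1ccc(cc1)CCc1ccc(OC)c(C=O)c1Oc1cccc(c1)CC2 | intermediate
15 | macrocyclic aryl formate (not isolated) | COc1ccc2cc1Oc1ccc(cc1)CCc1ccc(OC)c(OC=O)c1Oc1cccc(c1)CC2 | intermediate
16 | macrocyclic phenol (marchantin H dimethyl ether: OMe on ring D and at C4 of ring B) | COc1ccc2cc1Oc1ccc(cc1)CCc1ccc(OC)c(O)c1Oc1cccc(c1)CC2 | intermediate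
17 | marchantin H | Oc1ccc2cc1Oc1ccc(cc1)CCc1ccc(O)c(O)c1Oc1cccc(c1)CC2 | target

Total step count: 8. Longest linear sequence: 7 steps (steps 1, 2, 3, 5, 6, 7, 8); step 4 makes the ring B building block in a side branch.

Steps most likely to fail

1. Step 6 (macrocyclization). The addition–elimination may be slow, because C2 is activated by a single ortho formyl group whose acceptor strength is lowered by the neighbouring methoxy group. Intermolecular oligomerization or thermal degradation of the aldehyde could then outrun ring closure. The fallback uses nitro activation instead, sets out from 7 and returns at 16. Compound 7 is hydroborated as in step 5 to alkylborane 11 and coupled (Pd(dppf)Cl2, K3PO4 monohydrate, DMF, rt) with 1-bromo-2-fluoro-4-methoxy-3-nitrobenzene F1. F1 is made from purchased 3-fluoro-2-nitroanisole by bromination para to the methoxy group (NBS, CF3CO2H). The coupling should give the nitro-activated open-chain silyl ether F2. CsF in DMF at rt and 0.003 M should then give, through the cesium phenoxide F3, the nitro macrocycle F4 by nitro-activated SNAr macroetherification. Reduction (Fe, NH4Cl, EtOH/H2O, 70 °C) should give the amino macrocycle F5. Diazotization (NaNO2, aq. H2SO4, THF, 0 °C) to the diazonium hydrogen sulfate F6 and hydroxydediazoniation (Cu(NO3)2, Cu2O, H2O, rt) should deliver phenol 16.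

2. Step 3 (Chan–Lam coupling). Transmetalation and C–O bond formation at copper may be sluggish with the ortho-methoxy phenol, so that protodeboronation and oxidative homocoupling consume the boronic acid. The fallback sets out from 5 and returns at 7. Palladium-catalysed C–O coupling of 5 with 4-bromobenzaldehyde (Pd(OAc)2, tBuXPhos, K3PO4, toluene, 100 °C; fluoride-free, so the silyl ether is kept) should give 4-(2-methoxy-5-{2-[3-(triisopropylsilyloxy)phenyl]ethyl}phenoxy)benzaldehyde F7. Wittig methylenation (Ph3PCH3Br, KOtBu, THF, 0 °C) should then give 7.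

3. Step 5 (second B-alkyl Suzuki coupling). Hydride transfer from boron to the formyl group of 10, or hydrolytic displacement of the activated fluoride by aqueous base, may compete with cross-coupling. The fallback sets out from 7 and 10 and returns at 12. Mizoroki–Heck coupling (Pd(OAc)2, P(o-tol)3, Et3N, DMF, 90 °C) should give the (E)-stilbene F8. Diimide reduction (dipotassium azodicarboxylate, AcOH, THF, 40 °C) should saturate the C=C bond without touching the aldehyde, the aryl fluoride or the silyl ether, giving 12.

Further compounds

F1 | step 6 | 1-bromo-2-fluoro-4-methoxy-3-nitrobenzene | COc1ccc(Br)c(F)c1[N+](=O)[O-]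
F2 | step 6 | triisopropyl{3-[2-(3-{4-[2-(2-fluoro-4-methoxy-3-nitrophenyl)ethyl]phenoxy}-4-methoxyphenyl)ethyl]phenoxy}silane | COc1ccc(CCc2cccc(O[Si](C(C)C)(C(C)C)C(C)C)c2)cc1Oc1ccc(CCc2ccc(OC)c([N+](=O)[O-])c2F)cc1
F3 | step 6 | cesium phenoxide formed by desilylation of F2 | [Cs+].[O-]c1cccc(CCc2ccc(OC)c(Oc3ccc(CCc4ccc(OC)c([N+](=O)[O-])c4F)cc3)c2)c1
F4 | step 6 | nitro macrocycle (nitro at C3 of ring B) | COc1ccc2cc1Oc1ccc(cc1)CCc1ccc(OC)c([N+](=O)[O-])c1Oc1cccc(c1)CC2
F5 | step 6 | amino macrocycle (NH2 at C3 of ring B) | COc1ccc2cc1Oc1ccc(cc1)CCc1ccc(OC)c(N)c1Oc1cccc(c1)CC2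
F6 | step 6 | macrocyclic arenediazonium hydrogen sulfate | COc1ccc2cc1Oc1ccc(cc1)CCc1ccc(OC)c([N+]#N)c1Oc1cccc(c1)CC2.OS(=O)(=O)[O-]
F7 | step 3 | 4-(2-methoxy-5-{2-[3-(triisopropylsilyloxy)phenyl]ethyl}phenoxy)benzaldehyde | COc1ccc(CCc2cccc(O[Si](C(C)C)(C(C)C)C(C)C)c2)cc1Oc1ccc(C=O)cc1
F8 | step 5 | (E)-stilbene from Heck coupling of 7 and 10 | COc1ccc(CCc2cccc(O[Si](C(C)C)(C(C)C)C(C)C)c2)cc1Oc1ccc(/C=C/c2ccc(OC)c(C=O)c2F)cc1
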